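The dawn run, with 0.16 M of protic impurity, stands ahead of the noon run, with 0.24 M: at 4.00 min it reads 15.4% of ring, where a straight line between the noon readings gives 13.6%.

| setting | noon | dawn | flask |
|---|---|---|---|
| substrate | 0.80 M | 0.80 M | 0.80 M |
| activator | 0.80 M | 0.80 M | 0.800 M |
| protic impurity | 0.24 M | 0.16 M | 0.240 M |
| remark | the very flask that is asked about, followed so far | run made earlier |  |
| time |  |  | 30 min |

| noon: time / min | noon: ring / % | dawn: time / min | dawn: ring / % |
|---|---|---|---|
| 1.50 | 4.4 | 0.333 | 0.2 |
| 5.00 | 17.3 | 0.500 | 0.6 |
| 8.00 | 23.4 | 0.833 | 1.2 |
| 12.0 | 29.0 | 1.33 | 3.9 |
| 20.0 | 33.7 | 2.00 | 7.6 |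
| 25.0 | 35.2 | 3.00 | 11.1 |
| 30.0 | 35.6 | 4.00 | 15.4 |

(each reading ± 0.5 percentage points)

- larch: at 30 min add activator, 100% of the amount charged, then wait 30 min
- elm: at 30 min add substrate, 50.0% of the amount charged, then wait 30 min
- ash: change nothing and wait 30 min more
- alder: at 30 min take out 90% of the ring then present, then wait 30 min

1. ring, in percent of the substrate first charged, at 30 min
2. the remedy with the largest gain of ring, or "none" below 2 percentage points (larch / elm / ash / alder / none)
3. ring present, with what was taken out counted in, in percent of the substrate first charged, after larch
4. ring present, with what was taken out counted in, in percent of the substrate first charged, after ash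

- removed ring is counted in
- additions bring no volume worth counting

I build the noon flask up in steps. With the main step by itself, one activator per ring, the equal charges of substrate and activator allow 100% of ring. Next I let the protic impurity take one activator each, early on. That leaves a working charge, activator minus impurity, of 0.560 M in the noon run and 0.640 M in the dawn run, and it lowers the noon ceiling to 70.0%. The ratio of working charges, 1.14, stands beside the reading ratio of 1.13, which carries the scatter of the readings.

The noon run reads 35.6% at its last point, or 0.285 M of ring, below that ceiling, so I count on some further loss that a reading of ring does not identify. I name what remains the working yield, ring formed per working activator: 0.509.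

The noon run climbs 1.9 percentage points between 20.0 min and 30.0 min, so I take now near 35.6% and ash near 36.6%. Of the options, larch is the one that adds working activator. I assume the fresh charge meets no impurity, since the first charge exceeded it. I also assume, without proof, that the working yield carries over to a flask that has already spent substrate; on that assumption its 0.800 M gives 86.5%, so larch is my choice.

The forecast says 35.8% (35.2% to 36.4%), larch as the best remedy with 58% (50% to 64%), below my figure, and 36.2% (35.6% to 37.5%) after ash, holding that “Fresh activator should restart the reaction”.

The flask gives 36.5% now, 39.0% after ash, and larch as the best remedy, reaching 53.8%.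

    2 activator → homo dimer (k = 6.60 × 10⁻⁴ /M/s)
    substrate + activator → activated form (k = 0.00560 /M/s)
    substrate + activated form → side product (k = 0.00800 /M/s)
    substrate + activated form → open dimer (k = 4.90 × 10⁻⁴ /M/s)
    activator + protic impurity → quenched reagent (k = 0.120 /M/s)
    activated form → ring (k = 0.00550 /s)

At 30.0 min this flask holds 19.7% of substrate and 40.7% as side product. The gain of larch over now, taken per fresh activator, is a working yield of 0.172, against 0.509 for the first charge. The neighbour flask with 2.0 M of activator has a working charge of 1.76 M and reaches 63.9% of ring, a working yield of 0.290, with 0.237% of its substrate left.

The earlier runs and the new flask stem from a simulated flask from invented constants; scatter was added.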